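Ring C is cut at both bonds to ring A, O1–C8a and C4–C4a, so that ring A arrives as a 3,5-dimethoxy-6-lavandulylbenzyne and C2–C4 as an (S)-3-aryl-3-silyloxypropanoate made by asymmetric aldol addition. In one operation fluoride unmasks alkoxide and aryne, the oxygen adds to C8a and the C4a anion acylates on the ester, closing the pyranone with C2 already set. The step exploits the ortho placement of O1 and the C4 carbonyl on ring A and the C5 oxygen beside C4a, which steers oxygen to C8a. The aryne precursor is an ortho-silylaryl triflate carrying the (R)-lavandulyl chain; chelation-controlled 5-O-demethylation ends the route.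

Key step: step 10

Remark: (±)-lavandulol, 2,4-dihydroxy-5-methoxybenzaldehyde and 1-methoxy-1-(trimethylsilyloxy)ethene are taken as catalogue chemicals; the (R) side-chain centre of the target corresponds in space to (S)-lavandulol, because the sequence-rule priorities change when CH2OH becomes CH2Ar.

Step 1
Reactants: 1 (±)-lavandulol
Product: 2 (S)-lavandulol
Conditions: vinyl acetate, immobilised Candida antarctica lipase B, hexane, rt, to about 60% conversion; chromatography
Reagents that add atoms: none
Why: Lipase-catalysed kinetic resolution by enantioselective transesterification: the enzyme is expected to acetylate the (R)-alcohol faster, so running past half conversion should leave the (S)-alcohol enriched, the enzyme's active site selecting the stereocentre.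

Step 2
Reactants: 2 (S)-lavandulol
Product: 3 (S)-lavandulyl bromide
Conditions: CBr4, PPh3, CH2Cl2, 0 °C
Reagents that add atoms: carbon tetrabromide, BrC(Br)(Br)Br
Why: Appel reaction: bromide displaces the primary alkoxyphosphonium ion in an SN2 step that does not touch the neighbouring stereocentre.

Step 3
Reactants: 4 3,5-dimethoxyphenol
Product: 5 1,3-dimethoxy-5-(methoxymethoxy)benzene
Conditions: MOMCl, iPr2NEt, CH2Cl2, 0 °C → rt
Reagents that add atoms: chloromethyl methyl ether (MOMCl), COCCl
Why: Williamson-type O-alkylation of the phenol; the MOM ether is the directing group for both later ortho-metalations.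

Step 4
Reactants: 5 1,3-dimethoxy-5-(methoxymethoxy)benzene; 3 (S)-lavandulyl bromide
Product: 8 1,5-dimethoxy-3-(methoxymethoxy)-2-[(2R)-5-methyl-2-(prop-1-en-2-yl)hex-4-en-1-yl]benzene, via aryllithium 6 (not isolated), via arylmagnesium bromide 7 (not isolated)
Conditions: 5 (1.5 equiv), n-BuLi, THF, 0 °C; MgBr2·OEt2; then 3, Li2CuCl4 (5 mol%), THF/NMP, −20 °C → rt
Reagents that add atoms: none
Why: Directed ortho-metalation at the position flanked by OMOM and OMe (OMOM is the stronger director, so this site is expected over the one between the two OMe groups), then copper-catalysed Grignard alkylation, an SN2-type substitution at CH2 that leaves the stereocentre intact (its descriptor becomes R only through the priority change).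

Step 5
Reactants: 8 1,5-dimethoxy-3-(methoxymethoxy)-2-[(2R)-5-methyl-2-(prop-1-en-2-yl)hex-4-en-1-yl]benzene
Product: 10 {2,4-dimethoxy-6-(methoxymethoxy)-5-[(2R)-5-methyl-2-(prop-1-en-2-yl)hex-4-en-1-yl]phenyl}trimethylsilane, via aryllithium 9 (not isolated)
Conditions: n-BuLi, TMEDA, THF, 0 °C; TMSCl, −78 °C → rt
Reagents that add atoms: chlorotrimethylsilane (TMSCl), C[Si](C)(C)Cl
Why: Second directed ortho-metalation at the only remaining C–H flanked by OMOM and OMe (cooperative direction, favoured over the C–H between two OMe groups), then C-silylation.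

Step 6
Reactants: 10 {2,4-dimethoxy-6-(methoxymethoxy)-5-[(2R)-5-methyl-2-(prop-1-en-2-yl)hex-4-en-1-yl]phenyl}trimethylsilane
Product: 12 3,5-dimethoxy-2-[(2R)-5-methyl-2-(prop-1-en-2-yl)hex-4-en-1-yl]-6-(trimethylsilyl)phenol, via aryl silyl ether 11 (not isolated)
Conditions: TMSOTf, 2,2'-bipyridyl, CH2Cl2, 0 °C → rt; then H2O
Reagents that add atoms: none
Why: Non-acidic cleavage of an aromatic MOM ether (silyl triflate activation buffered by bipyridyl, aryl silyl ether, hydrolysis), chosen so that the electron-rich arylsilane is not protodesilylated and the diene is not protonated.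

Step 7
Reactants: 12 3,5-dimethoxy-2-[(2R)-5-methyl-2-(prop-1-en-2-yl)hex-4-en-1-yl]-6-(trimethylsilyl)phenol
Product: 13 3,5-dimethoxy-2-[(2R)-5-methyl-2-(prop-1-en-2-yl)hex-4-en-1-yl]-6-(trimethylsilyl)phenyl trifluoromethanesulfonate
Conditions: Tf2O, pyridine, CH2Cl2, −78 → 0 °C
Reagents that add atoms: trifluoromethanesulfonic anhydride (Tf2O), O=S(=O)(OS(=O)(=O)C(F)(F)F)C(F)(F)F
Why: O-sulfonylation of the phenol under amine buffering completes the ortho-silylaryl triflate, the fluoride-triggered aryne precursor.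

Step 8
Reactants: 14 2,4-dihydroxy-5-methoxybenzaldehyde
Product: 15 5-methoxy-2,4-bis(methoxymethoxy)benzaldehyde
Conditions: MOMCl, iPr2NEt, CH2Cl2, 0 °C → reflux
Reagents that add atoms: chloromethyl methyl ether (MOMCl), COCCl
Why: Double Williamson-type O-alkylation; MOM ethers are stable to fluoride and alkoxide in the key step.

Step 9
Reactants: 15 5-methoxy-2,4-bis(methoxymethoxy)benzaldehyde
Product: 16 methyl (3S)-3-[5-methoxy-2,4-bis(methoxymethoxy)phenyl]-3-[(trimethylsilyl)oxy]propanoate
Conditions: 1-methoxy-1-(trimethylsilyloxy)ethene, Ti(OiPr)4 (5 mol%), Schiff base ligand from 2-amino-2'-hydroxy-1,1'-binaphthyl and 3-bromo-5-tert-butylsalicylaldehyde, 3,5-di-tert-butylsalicylic acid, Et2O, −10 °C; non-aqueous work-up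
Reagents that add atoms: 1-methoxy-1-(trimethylsilyloxy)ethene, C=C(OC)O[Si](C)(C)C
Why: Catalytic enantioselective Mukaiyama acetate aldol addition with silyl transfer, which gives the O-silyl adduct directly; the antipode of the binaphthyl ligand that opens the Si face of the aldehyde is used, which sets the (S) carbinol centre.

Step 10
Reactants: 13 3,5-dimethoxy-2-[(2R)-5-methyl-2-(prop-1-en-2-yl)hex-4-en-1-yl]-6-(trimethylsilyl)phenyl trifluoromethanesulfonate; 16 methyl (3S)-3-[5-methoxy-2,4-bis(methoxymethoxy)phenyl]-3-[(trimethylsilyl)oxy]propanoate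
Product: 20 (2S)-5,7-dimethoxy-2-[5-methoxy-2,4-bis(methoxymethoxy)phenyl]-8-[(2R)-5-methyl-2-(prop-1-en-2-yl)hex-4-en-1-yl]-2,3-dihydro-4H-chromen-4-one, via potassium alkoxide 17 (not isolated), via aryne 18 (not isolated), via aryl anion 19 (not isolated)
Conditions: 16 (1.5 equiv), KF, 18-crown-6, THF, −20 °C; 13 added slowly; −20 → 0 °C; AcOH quench
Reagents that add atoms: none
Why: Proposed new method: fluoride cleaves the O–Si bond of 16 to the alkoxide 17 and triggers 1,2-elimination of 13 to the aryne 18; the alkoxide oxygen adds to C8a, the aryl anion 19 formed at C4a attacks the pendant methyl ester and loss of methoxide (which ends as MeOSiMe3) gives the ketone, so O1–C8a and C4a–C4 form in one operation. The closest known reaction type is the fluoride-induced annulation of arynes with ortho-hydroxybenzoates to xanthones (O-arylation followed by intramolecular acyl substitution), which has not been shown for an aliphatic β-silyloxy ester. Ring C is closed by intermolecular C–O bond formation followed by a 6-exo-trig attack of the aryl anion on the ester carbonyl. No stereocentre is created: C2 comes from 16 with its C–O bond untouched, and the side-chain centre is remote. The regiochemistry needed (oxygen at C8a, acyl at C4a) is secured by the C5 methoxy group beside the triple bond, whose inductive effect distorts the aryne so that the nucleophile attacks the distal carbon C8a and the charge develops at C4a next to oxygen, the alkyl group at C8 being electronically neutral. The chemoselectivity needed (acylation before protonation of 19, alkoxide capture before an intramolecular ene reaction of 18 with its prenyl terminus, no base-induced opening at C2) is addressed by the aprotic silyl-ether form of the nucleophile, its excess with slow addition of 13, and a cold acidic quench.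

Step 11
Reactants: 20 (2S)-5,7-dimethoxy-2-[5-methoxy-2,4-bis(methoxymethoxy)phenyl]-8-[(2R)-5-methyl-2-(prop-1-en-2-yl)hex-4-en-1-yl]-2,3-dihydro-4H-chromen-4-one
Product: 21 (2S)-2-(2,4-dihydroxy-5-methoxyphenyl)-5-hydroxy-7-methoxy-8-[(2R)-5-methyl-2-(prop-1-en-2-yl)hex-4-en-1-yl]-2,3-dihydro-4H-chromen-4-one
Conditions: BCl3, CH2Cl2, −78 → 0 °C; MeOH quench at −78 °C, aq. NaHCO3
Reagents that add atoms: none
Why: Chelation-controlled Lewis-acid ether cleavage: BCl3 held by the C4 carbonyl should remove only the peri 5-O-methyl group and the two acetal-type MOM groups, while the unchelated 7- and 5'-methoxy groups, the alkenes and C2 should survive at low temperature.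

Compound list
1 | (±)-lavandulol, racemic 5-methyl-2-(prop-1-en-2-yl)hex-4-en-1-ol | C=C(C)C(CO)CC=C(C)C | starting material
2 | (S)-lavandulol, (2S)-5-methyl-2-(prop-1-en-2-yl)hex-4-en-1-ol | C=C(C)[C@H](CC=C(C)C)CO | intermediate
3 | (S)-lavandulyl bromide, (3S)-3-(bromomethyl)-2,6-dimethylhepta-1,5-diene | C=C(C)[C@H](CC=C(C)C)CBr | intermediate
4 | 3,5-dimethoxyphenol | COc1cc(O)cc(OC)c1 | starting material
5 | 1,3-dimethoxy-5-(methoxymethoxy)benzene | COCOc1cc(OC)cc(OC)c1 | intermediate
6 | [2,4-dimethoxy-6-(methoxymethoxy)phenyl]lithium | [Li]c1c(OC)cc(OC)cc1OCOC | intermediate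
7 | [2,4-dimethoxy-6-(methoxymethoxy)phenyl]magnesium bromide | Br[Mg]c1c(OC)cc(OC)cc1OCOC | intermediate
8 | 1,5-dimethoxy-3-(methoxymethoxy)-2-[(2R)-5-methyl-2-(prop-1-en-2-yl)hex-4-en-1-yl]benzene | C=C(C)[C@H](CC=C(C)C)Cc1c(OC)cc(OC)cc1OCOC | intermediate
9 | {2,4-dimethoxy-6-(methoxymethoxy)-5-[(2R)-5-methyl-2-(prop-1-en-2-yl)hex-4-en-1-yl]phenyl}lithium | C=C(C)[C@H](CC=C(C)C)Cc1c(OC)cc(OC)c([Li])c1OCOC | intermediate
10 | {2,4-dimethoxy-6-(methoxymethoxy)-5-[(2R)-5-methyl-2-(prop-1-en-2-yl)hex-4-en-1-yl]phenyl}trimethylsilane | C=C(C)[C@H](CC=C(C)C)Cc1c(OC)cc(OC)c([Si](C)(C)C)c1OCOC | intermediate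
11 | {2,4-dimethoxy-5-[(2R)-5-methyl-2-(prop-1-en-2-yl)hex-4-en-1-yl]-6-[(trimethylsilyl)oxy]phenyl}trimethylsilane | C=C(C)[C@H](CC=C(C)C)Cc1c(OC)cc(OC)c([Si](C)(C)C)c1O[Si](C)(C)C | intermediate
12 | 3,5-dimethoxy-2-[(2R)-5-methyl-2-(prop-1-en-2-yl)hex-4-en-1-yl]-6-(trimethylsilyl)phenol | C=C(C)[C@H](CC=C(C)C)Cc1c(OC)cc(OC)c([Si](C)(C)C)c1O | intermediate
13 | 3,5-dimethoxy-2-[(2R)-5-methyl-2-(prop-1-en-2-yl)hex-4-en-1-yl]-6-(trimethylsilyl)phenyl trifluoromethanesulfonate | C=C(C)[C@H](CC=C(C)C)Cc1c(OC)cc(OC)c([Si](C)(C)C)c1OS(=O)(=O)C(F)(F)F | intermediate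
14 | 2,4-dihydroxy-5-methoxybenzaldehyde | O=Cc1cc(OC)c(O)cc1O | starting material
15 | 5-methoxy-2,4-bis(methoxymethoxy)benzaldehyde | O=Cc1cc(OC)c(OCOC)cc1OCOC | intermediate
16 | methyl (3S)-3-[5-methoxy-2,4-bis(methoxymethoxy)phenyl]-3-[(trimethylsilyl)oxy]propanoate | C[Si](C)(C)O[C@H](c1cc(OC)c(OCOC)cc1OCOC)CC(=O)OC | intermediate
17 | potassium (1S)-3-methoxy-1-[5-methoxy-2,4-bis(methoxymethoxy)phenyl]-3-oxopropan-1-olate | [K+].[O-][C@H](c1cc(OC)c(OCOC)cc1OCOC)CC(=O)OC | intermediate
18 | 4,6-dimethoxy-3-[(2R)-5-methyl-2-(prop-1-en-2-yl)hex-4-en-1-yl]-1,2-didehydrobenzene (aryne) | C=C(C)[C@H](CC=C(C)C)CC1=C(OC)C=C(OC)C#C1 | intermediate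
19 | potassium salt of the aryl anion at C4a of methyl (3S)-3-{3,5-dimethoxy-2-[(2R)-5-methyl-2-(prop-1-en-2-yl)hex-4-en-1-yl]phenoxy}-3-[5-methoxy-2,4-bis(methoxymethoxy)phenyl]propanoate | C=C(C)[C@H](CC=C(C)C)Cc1c(OC)cc(OC)[c-]c1O[C@H](c1cc(OC)c(OCOC)cc1OCOC)CC(=O)OC.[K+] | intermediate
20 | (2S)-5,7-dimethoxy-2-[5-methoxy-2,4-bis(methoxymethoxy)phenyl]-8-[(2R)-5-methyl-2-(prop-1-en-2-yl)hex-4-en-1-yl]-2,3-dihydro-4H-chromen-4-one | C=C(C)[C@H](CC=C(C)C)Cc1c(OC)cc(OC)c2c1O[C@H](c1cc(OC)c(OCOC)cc1OCOC)CC2=O | intermediate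
21 | (2S)-2-(2,4-dihydroxy-5-methoxyphenyl)-5-hydroxy-7-methoxy-8-[(2R)-5-methyl-2-(prop-1-en-2-yl)hex-4-en-1-yl]-2,3-dihydro-4H-chromen-4-one | C=C(C)[C@H](CC=C(C)C)Cc1c(OC)cc(O)c2c1O[C@H](c1cc(OC)c(O)cc1O)CC2=O | target

Total step count: 11
Longest linear sequence: 8 steps (steps 1, 2, 4, 5, 6, 7, 10, 11)

Steps most likely to fail

Step 10 (Proposed new method). What may go wrong: interception of the aryne by its own prenyl terminus in an intramolecular ene reaction; proton transfer to the aryl anion, including from C3–H with β-elimination of the aryloxide, before it can acylate; retro-aldol or ring-opening equilibration that erodes the configuration at C2. The fallback uses known reactions, sets out from 16 and 13 and comes back at 20; it separates the two bond formations. 16 is desilylated (aqueous citric acid, MeOH) to methyl (3S)-3-hydroxy-3-[5-methoxy-2,4-bis(methoxymethoxy)phenyl]propanoate F1. F1, used in large excess because no aryl anion has to survive, is O-arylated by the aryne from 13 (KF, 18-crown-6, THF, −20 °C; aryne O–H insertion of an aliphatic alcohol). This should give, with the same regiochemistry and hydrogen at C4a, the aryl ether methyl (3S)-3-{3,5-dimethoxy-2-[(2R)-5-methyl-2-(prop-1-en-2-yl)hex-4-en-1-yl]phenoxy}-3-[5-methoxy-2,4-bis(methoxymethoxy)phenyl]propanoate F2. Saponification (LiOH, THF/H2O, 0 °C) gives the corresponding propanoic acid F3. Intramolecular Friedel–Crafts acylation (TFAA, CH2Cl2, −20 → 0 °C) at C4a, the only free position ortho to the ether oxygen and activated by both methoxy groups, closes ring C and returns to 20. The fallback shares the ene risk, which the large excess of F1 is meant to suppress, and its last step exposes the alkenes and the benzylic ether to acid.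

Step 4. What may go wrong: slow substitution at the β-branched primary carbon, so that elimination to the conjugated diene and homocoupling of the aryl metal take over. The fallback reverses the polarity, sets out from 5 and 3 and comes back at 8. 5 is lithiated as in the route and iodinated (I2, THF, −78 °C) to 2-iodo-1,5-dimethoxy-3-(methoxymethoxy)benzene F4. 3 is converted by zinc insertion (Zn dust, LiCl, THF) into [(2S)-5-methyl-2-(prop-1-en-2-yl)hex-4-en-1-yl]zinc bromide F5. Negishi coupling (Pd(OAc)2, SPhos, THF, rt) joins the two to 8.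

Step 11. What may go wrong: hydrochlorination or cationic cyclisation of the side-chain alkenes, cleavage of a second methyl ether, and acid-induced opening at C2 with loss of configuration. The fallback avoids the boron halide and separates the two deprotections; it sets out from 20 and comes back at 21. MgI2·OEt2 (toluene/Et2O, 60 °C) should remove only the chelated 5-O-methyl group and give (2S)-5-hydroxy-7-methoxy-2-[5-methoxy-2,4-bis(methoxymethoxy)phenyl]-8-[(2R)-5-methyl-2-(prop-1-en-2-yl)hex-4-en-1-yl]-2,3-dihydro-4H-chromen-4-one F6. Methanolysis of the two acetals (dilute HCl, MeOH, rt) then gives 21.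

Further compounds
F1 | step 10 | methyl (3S)-3-hydroxy-3-[5-methoxy-2,4-bis(methoxymethoxy)phenyl]propanoate | O[C@H](c1cc(OC)c(OCOC)cc1OCOC)CC(=O)OC
F2 | step 10 | methyl (3S)-3-{3,5-dimethoxy-2-[(2R)-5-methyl-2-(prop-1-en-2-yl)hex-4-en-1-yl]phenoxy}-3-[5-methoxy-2,4-bis(methoxymethoxy)phenyl]propanoate | C=C(C)[C@H](CC=C(C)C)Cc1c(OC)cc(OC)cc1O[C@H](c1cc(OC)c(OCOC)cc1OCOC)CC(=O)OC
F3 | step 10 | (3S)-3-{3,5-dimethoxy-2-[(2R)-5-methyl-2-(prop-1-en-2-yl)hex-4-en-1-yl]phenoxy}-3-[5-methoxy-2,4-bis(methoxymethoxy)phenyl]propanoic acid | C=C(C)[C@H](CC=C(C)C)Cc1c(OC)cc(OC)cc1O[C@H](c1cc(OC)c(OCOC)cc1OCOC)CC(=O)O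
F4 | step 4 | 2-iodo-1,5-dimethoxy-3-(methoxymethoxy)benzene | COCOc1cc(OC)cc(OC)c1I
F5 | step 4 | [(2S)-5-methyl-2-(prop-1-en-2-yl)hex-4-en-1-yl]zinc bromide | C=C(C)[C@H](CC=C(C)C)C[Zn]Br
F6 | step 11 | (2S)-5-hydroxy-7-methoxy-2-[5-methoxy-2,4-bis(methoxymethoxy)phenyl]-8-[(2R)-5-methyl-2-(prop-1-en-2-yl)hex-4-en-1-yl]-2,3-dihydro-4H-chromen-4-one | C=C(C)[C@H](CC=C(C)C)Cc1c(OC)cc(O)c2c1O[C@H](c1cc(OC)c(OCOC)cc1OCOC)CC2=O
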